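- In the flask, the D fed stands as D, E, Q or something unread, so once the dose ends at 3.0 h those shares sum to the charge. D, at 0.25 M against 0.375 M of X, is the limiting reagent, and its balance is the one to write.

| setting | south-east | south-west | north | flask |
|---|---|---|---|---|
| D | 0.25 M (fed, over 3.0 h) | 0.25 M (fed, over 3.0 h) | 0.25 M (fed, over 3.0 h) | 0.25 M (fed, over 3.0 h) |
| X | 0.375 M | 0.375 M | 0.375 M | 0.375 M |
| G | 40 mM | 40 mM | 20 mM | 40 mM |
| J | 3.4 mM | 7.5 mM | 5 mM | 5.0 mM |
| remark | run made earlier; the fed solution adds 0.10 times the starting volume | run made earlier; the fed solution adds 0.10 times the starting volume | run made earlier; the fed solution adds 0.10 times the starting volume | the fed solution adds 0.10 times the starting volume |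
| time |  |  |  | 3.0 h |

| run | time / h | Q / % | E / % |
|---|---|---|---|
| south-east | 0.250 | 0.5 | 0 |
| south-east | 0.417 | 0.3 | 1.0 |
| south-east | 0.667 | 1.4 | 1.7 |
| south-east | 1.00 | 0.3 | 2.9 |
| south-east | 1.50 | 0.3 | 7.3 |
| south-east | 2.50 | 3.9 | 16.7 |
| south-east | 4.00 | 11.6 | 27.3 |
| south-west | 0.500 | 0 | 0 |
| south-west | 1.00 | 0.8 | 3.8 |
| south-west | 1.50 | 2.7 | 7.8 |
| south-west | 2.00 | 3.8 | 8.7 |
| south-west | 2.50 | 7.5 | 12.0 |
| south-west | 3.00 | 10.1 | 17.2 |
| south-west | 4.00 | 18.3 | 20.4 |
| north | 0.250 | 0 | 0.3 |
| north | 0.500 | 0 | 0.5 |
| north | 1.00 | 0.4 | 0 |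
| north | 2.00 | 1.1 | 5.6 |
| north | 4.00 | 6.9 | 12.9 |

(scatter of a reading: 1 percentage point)

- charges are per starting volume, the dose included; the dosed solution carries all of it
- percentages count the whole charge, also what has not yet gone in

* Q present at 3.0 h, in percent of the D charged
* E present at 3.0 h, in percent of the D charged
* D present at 3.0 h, in percent of the D charged
* concentration of X at 3.0 h, in M

- At 4.00 h, E + Q reads 38.9 % in the south-east run and 38.7 % in the south-west run, though [J] differs between them. The north run, with half the [G], reads 19.8 %. So the sum at 40 mM of G can be taken across to the flask, whose [J] lies between.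
- Bound from above: the south-east sum at 2.50 h already reads 20.6 % and reads higher at 4.00 h, and an unread form can only lower D, so D in the flask at 3.0 h should stand below 79.4 %, within the scatter of the readings.
- Bound from below: the south-east sum at 4.00 h puts D in the flask above 61.1 %, within the same scatter and provided the unread form is small.
- Tightened: the remainder, the charge minus E + Q read at the end of the dose, is 72.7 % from the south-west run. A straight line between the two south-east readings gives 73.3 %. Each reading carries a scatter of 1 percentage point. The reckoning here commits to the remainder.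
- The forecast gives Q 7.3 %, E 18.5 %, D 74.2 % and X 0.282 M, on the ground: “So D→E is first order in D and in G and does not depend on J.” Its D lies inside the outer bracket and just above the tightened pair.
- The flask gives Q 8.02 %, E 18.1 %, D 73.0 % and X 0.313 M, so D lies inside the bracket, beside the remainder 72.7 %.

    X + G → Z (k = 0.310 M⁻¹ h⁻¹)
    X + J + E → J + Q (k = 230 M⁻² h⁻¹)
    D + G → G + E (k = 7.40 M⁻¹ h⁻¹)
    E → L (k = 0.0380 h⁻¹)

- While D went in, D + G → G + E ran on a G that fell to 84.5 % of its charge by 1.50 h and 72.5 % by 3.00 h, with Z holding the other 27.5 %. The step to Q followed late, with 1.6 % of its turnover up to 3.0 h behind it at 0.600 h, while E → L had turned over 0.853 % of the charge by 3.0 h, which brings D, E, Q and L together to >99.9 %.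
- With 1.0 M of D and the other charges as in the flask, the remainder carries over as a share provided D + G → G + E, first order in D, runs on a like [G]: 72.7 % of the charge should stand as D. That neighbour flask gives D 72.9 %, with G at 73.5 % of its charge against 72.5 % in the flask, and X at 0.263 M.

(The readings are simulated from invented constants, noise included.)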